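**Retrosynthetic overview**
- The last bond made is the ester C–O bond (Yamaguchi). It joins the epoxy-ketol core to the C10 acid (E)-2-methyl-4-(tigloyloxy)but-2-enoic acid.
- The C10 acid comes from tiglic acid and tert-butyl (E)-4-hydroxy-2-methylbut-2-enoate. The C2–C3 bond of the latter is made by an intermolecular aldol addition of the tert-butyl propionate enolate to TBSOCH2CHO, followed by E1cB dehydration. This is the key C–C bond and the only one made in the route.
- The core comes from (S)-(+)-carvone: Rubottom oxidation sets C6–O anti to the isopropenyl group, the OH is protected as its TBS ether, and Weitz–Scheffer epoxidation follows, also anti to the isopropenyl group.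
- Ring order: the carbocycle is bought with carvone. The oxirane is the only ring formed, and it is closed before the side chain is attached.

Assumption: LDA and TBAF are used as the commercial solutions. Monocyclic compounds carry carvone numbering (C1 = C=O, C2 = C–CH3, C5 = C–isopropenyl, C6 = α′ carbon).

**Core**

Step 1
Reactants: 1 (S)-(+)-carvone
Product: 3 {[(3S)-6-methyl-3-(prop-1-en-2-yl)cyclohexa-1,5-dien-1-yl]oxy}trimethylsilane (carvone TMS dienol ether), via carvone lithium enolate 2 (not isolated)
Conditions: LDA (1.1 equiv), THF, −78 °C, 1 h; TMSCl (1.3 equiv), −78 → 0 °C; pentane/cold NaHCO3 work-up, used crude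
Reagents that add atoms: chlorotrimethylsilane (TMSCl), C[Si](C)(C)Cl
Why: Kinetic deprotonation of the enone by LDA takes place only at the α′-CH2 (C6) and O-silylation traps the cross-conjugated enolate (silyl enol ether formation), leaving the C5 stereocentre untouched.

Step 2
Reactants: 3 carvone TMS dienol ether
Product: 6 (5R,6R)-6-hydroxy-2-methyl-5-(prop-1-en-2-yl)cyclohex-2-en-1-one (trans-6-hydroxycarvone), via silyloxy oxirane 4 (not isolated), via 6-trimethylsilyloxycarvone 5 (not isolated)
Conditions: mCPBA (1.0 equiv), CH2Cl2, −20 → 0 °C; then cat. 1 M HCl, THF/H2O, 0 °C, 15 min; chromatography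
Reagents that add atoms: 3-chloroperbenzoic acid (mCPBA), O=C(OO)c1cccc(Cl)c1
Why: Rubottom oxidation, in which the electron-rich enol ether C1=C6 bond reacts far faster than the isopropenyl or C2=C3 bond, the peracid approaches anti to the neighbouring isopropenyl group and so sets C6 as R (OH trans to isopropenyl, also the more stable diequatorial isomer), and silyl migration followed by mild hydrolysis releases the ketol.

Step 3
Reactants: 6 trans-6-hydroxycarvone
Product: 7 (5R,6R)-6-[(tert-butyldimethylsilyl)oxy]-2-methyl-5-(prop-1-en-2-yl)cyclohex-2-en-1-one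
Conditions: TBSCl (1.5 equiv), imidazole (3 equiv), DMF, rt, 12 h
Reagents that add atoms: tert-butyldimethylsilyl chloride (TBSCl), CC(C)(C)[Si](C)(C)Cl
Why: Imidazole-promoted Corey silylation masks the ketol OH, which alkaline peroxide would otherwise cleave or isomerise, and no stereocentre is touched.

Step 4
Reactants: 7 TBS-protected trans-6-hydroxycarvone
Product: 8 (1S,3R,4R,6S)-3-[(tert-butyldimethylsilyl)oxy]-1-methyl-4-(prop-1-en-2-yl)-7-oxabicyclo[4.1.0]heptan-2-one
Conditions: 30% H2O2 (3 equiv), aq. NaOH (0.3 equiv), MeOH, 0 °C, 1 h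
Reagents that add atoms: hydrogen peroxide, OO
Why: Weitz–Scheffer nucleophilic epoxidation attacks only the enone C=C; hydroperoxide adds axially at the β-carbon anti to the equatorial isopropenyl group, as in carvone itself (the pseudo-equatorial OTBS shields neither face), and closure on the same face sets C1 (S) and C6 (S), so the oxirane is trans to isopropenyl and cis to OTBS.

Step 5
Reactants: 8 silyl-protected epoxy ketone
Product: 9 (1S,3R,4R,6S)-3-hydroxy-1-methyl-4-(prop-1-en-2-yl)-7-oxabicyclo[4.1.0]heptan-2-one
Conditions: TBAF (1.5 equiv), AcOH (1.5 equiv), THF, 0 °C → rt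
Reagents that add atoms: none
Why: Fluoride-driven desilylation (Si–F bond formation) of an activated α-keto silyl ether, with acetic acid buffering so that the freed ketol is never exposed to alkoxide and C3 and the oxirane stay intact.

**Side chain**

Step 6
Reactants: 10 (Z)-but-2-ene-1,4-diol
Product: 11 (Z)-1,4-bis[(tert-butyldimethylsilyl)oxy]but-2-ene
Conditions: TBSCl (2.2 equiv), imidazole (4.4 equiv), CH2Cl2, 0 °C → rt
Reagents that add atoms: tert-butyldimethylsilyl chloride (TBSCl), CC(C)(C)[Si](C)(C)Cl
Why: Corey silylation of two unhindered primary alcohols is essentially quantitative.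

Step 7
Reactants: 11 bis-silyl ether
Product: 13 [(tert-butyldimethylsilyl)oxy]acetaldehyde (two equivalents per 11), via secondary ozonide 12 (not isolated)
Conditions: O3, CH2Cl2, −78 °C; then Me2S, −78 °C → rt; short-path distillation, used fresh
Reagents that add atoms: ozone, [O-][O+]=O
Why: Criegee ozonolysis with reductive work-up cleaves the symmetric alkene into two identical aldehyde molecules, and silyl ethers are inert to ozone.

Step 8 (key C–C bond formation)
Reactants: 14 tert-butyl propionate; 13 [(tert-butyldimethylsilyl)oxy]acetaldehyde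
Product: 17 tert-butyl 4-[(tert-butyldimethylsilyl)oxy]-3-hydroxy-2-methylbutanoate (racemic syn/anti mixture), via propionate lithium enolate 15 (not isolated), via lithium aldolate 16 (not isolated)
Conditions: LDA (1.05 equiv), THF, −78 °C, 45 min; 13 (1.0 equiv), −78 °C, 30 min; AcOH (1.2 equiv) in THF, −78 °C
Reagents that add atoms: none
Why: Intermolecular lithium-enolate aldol addition, in which the fully preformed, non-self-condensing tert-butyl ester enolate adds fast and irreversibly at −78 °C to the reactive aldehyde and joins the C3 and C2 fragments, while the two new stereocentres need no control because both are erased in step 9.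

Step 9
Reactants: 17 aldol adduct
Product: 19 tert-butyl (E)-4-[(tert-butyldimethylsilyl)oxy]-2-methylbut-2-enoate, via mesylate 18 (not isolated)
Conditions: MsCl (1.3 equiv), Et3N (2 equiv), CH2Cl2, 0 °C, 30 min; then DBU (2.5 equiv), rt, 6 h
Reagents that add atoms: none
Why: Mesylation followed by DBU-induced E1cB elimination passes through the ester enolate, so both diastereomers converge on the thermodynamically preferred tiglate-type E-enoate (CH2OTBS trans to CO2tBu), and any trace of Z isomer is removed by chromatography.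

Step 10
Reactants: 19 silyloxy enoate
Product: 20 tert-butyl (E)-4-hydroxy-2-methylbut-2-enoate
Conditions: TBAF (1.3 equiv), AcOH (1.3 equiv), THF, 0 °C → rt
Reagents that add atoms: none
Why: Buffered fluoride desilylation frees the primary allylic alcohol without touching the tert-butyl ester, and the E geometry rules out lactonisation.

Step 11
Reactants: 20 hydroxy enoate; 21 tiglic acid [(E)-2-methylbut-2-enoic acid]
Product: 22 tert-butyl (E)-2-methyl-4-{[(E)-2-methylbut-2-enoyl]oxy}but-2-enoate
Conditions: DCC (1.2 equiv), DMAP (0.1 equiv), CH2Cl2, 0 °C → rt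
Reagents that add atoms: none
Why: Steglich esterification of an unhindered primary alcohol is dependable, and tiglic acid is already the stable E isomer so it cannot scramble.

Step 12
Reactants: 22 diester
Product: 23 (E)-2-methyl-4-{[(E)-2-methylbut-2-enoyl]oxy}but-2-enoic acid
Conditions: TFA/CH2Cl2 (1:4), 0 °C → rt, 2 h; toluene azeotrope
Reagents that add atoms: none
Why: Acidolysis of the tert-butyl ester through the tert-butyl cation is selective, because the primary allylic tiglate (its cation would be destabilised by the ester) and both electron-poor alkenes are inert to TFA.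

**Coupling**

Step 13
Reactants: 23 C10 acid; 9 epoxy ketol
Product: 25 (1S,3R,4R,6S)-1-methyl-2-oxo-4-(prop-1-en-2-yl)-7-oxabicyclo[4.1.0]heptan-3-yl (E)-2-methyl-4-{[(E)-2-methylbut-2-enoyl]oxy}but-2-enoate (target), via Yamaguchi mixed anhydride 24 (not isolated)
Conditions: 23 (1.3 equiv), 2,4,6-trichlorobenzoyl chloride (1.3 equiv), Et3N (1.5 equiv), toluene, rt, 1 h; then 9 (1.0 equiv), DMAP (1.5 equiv), 0 °C → rt
Reagents that add atoms: none
Why: Yamaguchi esterification, in which DMAP delivers the less hindered enoyl carbonyl of the mixed anhydride to the equatorial secondary OH, the C3–O bond is not broken so C3 stays R (also the thermodynamically preferred epimer), and the E-α-methyl enoates do not isomerise.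

**Compound list**
1 | (S)-(+)-carvone | C=C(C)[C@H]1CC=C(C)C(=O)C1 | starting material
2 | lithium cross-conjugated (C1=C6) enolate of (S)-carvone | C=C(C)[C@H]1CC=C(C)C([O-])=C1.[Li+] | intermediate
3 | {[(3S)-6-methyl-3-(prop-1-en-2-yl)cyclohexa-1,5-dien-1-yl]oxy}trimethylsilane | C=C(C)[C@H]1CC=C(C)C(O[Si](C)(C)C)=C1 | intermediate
4 | C1–C6 oxirane of 3, oxirane oxygen on the face opposite to isopropenyl | C=C(C)[C@H]1CC=C(C)[C@]2(O[Si](C)(C)C)O[C@H]12 | intermediate
5 | (5R,6R)-2-methyl-5-(prop-1-en-2-yl)-6-(trimethylsilyloxy)cyclohex-2-en-1-one | C=C(C)[C@H]1CC=C(C)C(=O)[C@@H]1O[Si](C)(C)C | intermediate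
6 | (5R,6R)-6-hydroxy-2-methyl-5-(prop-1-en-2-yl)cyclohex-2-en-1-one | C=C(C)[C@H]1CC=C(C)C(=O)[C@@H]1O | intermediate
7 | (5R,6R)-6-[(tert-butyldimethylsilyl)oxy]-2-methyl-5-(prop-1-en-2-yl)cyclohex-2-en-1-one | C=C(C)[C@H]1CC=C(C)C(=O)[C@@H]1O[Si](C)(C)C(C)(C)C | intermediate
8 | (1S,3R,4R,6S)-3-[(tert-butyldimethylsilyl)oxy]-1-methyl-4-(prop-1-en-2-yl)-7-oxabicyclo[4.1.0]heptan-2-one | C=C(C)[C@H]1C[C@@H]2O[C@]2(C)C(=O)[C@@H]1O[Si](C)(C)C(C)(C)C | intermediate
9 | (1S,3R,4R,6S)-3-hydroxy-1-methyl-4-(prop-1-en-2-yl)-7-oxabicyclo[4.1.0]heptan-2-one | C=C(C)[C@H]1C[C@@H]2O[C@]2(C)C(=O)[C@@H]1O | intermediate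
10 | (Z)-but-2-ene-1,4-diol | OC/C=C\CO | starting material
11 | (Z)-1,4-bis[(tert-butyldimethylsilyl)oxy]but-2-ene | CC(C)(C)[Si](C)(C)OC/C=C\CO[Si](C)(C)C(C)(C)C | intermediate
12 | 3,5-bis{[(tert-butyldimethylsilyl)oxy]methyl}-1,2,4-trioxolane (cis/trans mixture) | CC(C)(C)[Si](C)(C)OCC1OOC(CO[Si](C)(C)C(C)(C)C)O1 | intermediate
13 | [(tert-butyldimethylsilyl)oxy]acetaldehyde | CC(C)(C)[Si](C)(C)OCC=O | intermediate
14 | tert-butyl propionate | CCC(=O)OC(C)(C)C | starting material
15 | lithium enolate of tert-butyl propionate (mainly CH3 trans to OLi) | C/C=C(/[O-])OC(C)(C)C.[Li+] | intermediate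
16 | lithium alkoxide of 17 (racemic syn/anti mixture) | CC(C([O-])CO[Si](C)(C)C(C)(C)C)C(=O)OC(C)(C)C.[Li+] | intermediate
17 | tert-butyl 4-[(tert-butyldimethylsilyl)oxy]-3-hydroxy-2-methylbutanoate (racemic syn/anti mixture) | CC(C(O)CO[Si](C)(C)C(C)(C)C)C(=O)OC(C)(C)C | intermediate
18 | tert-butyl 4-[(tert-butyldimethylsilyl)oxy]-3-(methylsulfonyloxy)-2-methylbutanoate (racemic syn/anti mixture) | CC(C(CO[Si](C)(C)C(C)(C)C)OS(C)(=O)=O)C(=O)OC(C)(C)C | intermediate
19 | tert-butyl (E)-4-[(tert-butyldimethylsilyl)oxy]-2-methylbut-2-enoate | CC(C)(C)OC(=O)/C(C)=C/CO[Si](C)(C)C(C)(C)C | intermediate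
20 | tert-butyl (E)-4-hydroxy-2-methylbut-2-enoate | CC(C)(C)OC(=O)/C(C)=C/CO | intermediate
21 | tiglic acid, (E)-2-methylbut-2-enoic acid | C/C=C(\C)C(=O)O | starting material
22 | tert-butyl (E)-2-methyl-4-{[(E)-2-methylbut-2-enoyl]oxy}but-2-enoate | CC(C)(C)OC(=O)/C(C)=C/COC(=O)/C(C)=C/C | intermediate
23 | (E)-2-methyl-4-{[(E)-2-methylbut-2-enoyl]oxy}but-2-enoic acid | OC(=O)/C(C)=C/COC(=O)/C(C)=C/C | intermediate
24 | mixed anhydride of 23 and 2,4,6-trichlorobenzoic acid | O=C(OC(=O)/C(C)=C/COC(=O)/C(C)=C/C)c1c(Cl)cc(Cl)cc1Cl | intermediate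
25 | (1S,3R,4R,6S)-1-methyl-2-oxo-4-(prop-1-en-2-yl)-7-oxabicyclo[4.1.0]heptan-3-yl (E)-2-methyl-4-{[(E)-2-methylbut-2-enoyl]oxy}but-2-enoate | C=C(C)[C@H]1C[C@@H]2O[C@]2(C)C(=O)[C@@H]1OC(=O)/C(C)=C/COC(=O)/C(C)=C/C | target

**Totals**
- Total step count: 13.
- Longest linear sequence: 8 steps (steps 6–13, from 10). The core branch is 6 steps (steps 1–5 and 13).

**Three steps most likely to fail**

Step 2 (Rubottom oxidation). The peracid may partly epoxidise the isopropenyl group, and the trans/cis ratio at C6 may be only moderate. The fallback sets out from 1 and comes back at 6. It replaces the silyl enol ether and peracid by direct enolate hydroxylation with an oxidant that does not epoxidise alkenes. Compound 1 is deprotonated with NaHMDS in THF at −78 °C to give the sodium enolate of carvone F1. Adding 3-phenyl-2-(phenylsulfonyl)oxaziridine (Davis reagent) transfers oxygen to C6 anti to the isopropenyl group and gives the sodium alkoxide of trans-6-hydroxycarvone F2. Quenching with acetic acid at −78 °C delivers 6. The sodium counter-ion suppresses addition of the enolate to the sulfonimine by-product.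

Step 9 (mesylation and E1cB elimination). The E/Z ratio could be lower than expected, or DBU could partly deconjugate the γ-silyloxy enoate. The fallback sets out from 13 and comes back at 19. Aldehyde 13 is treated with the commercial stabilised ylide tert-butyl 2-(triphenylphosphoranylidene)propanoate in CH2Cl2 at rt (Wittig olefination). This gives the E-enoate 19 directly under neutral conditions, usually with E:Z of at least 95:5. It bypasses 17 and 18 and makes no compound outside the list (F0).

Step 13 (Yamaguchi esterification of the epoxy ketol). Compound 9 is a weakly nucleophilic, base-sensitive α-hydroxy-α′,β′-epoxy ketone, and it may react slowly or degrade with DMAP and Et3N. The fallback sets out from 6 (together with 23, activated as 24) and comes back at 25. It reverses the order of acylation and epoxidation, so steps 3–5 are dropped. The sturdier ketol 6 is acylated with 24 and DMAP in toluene to give (1R,6R)-3-methyl-2-oxo-6-(prop-1-en-2-yl)cyclohex-3-en-1-yl (E)-2-methyl-4-{[(E)-2-methylbut-2-enoyl]oxy}but-2-enoate F3. This is then epoxidised under anhydrous nucleophilic conditions (TBHP in decane, DBU, CH2Cl2, rt). Only the enone, and not the two much less electrophilic enoates, accepts tert-butyl peroxide. Attack again comes anti to the isopropenyl group, the esters are not hydrolysed, and 25 is obtained.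

**Further compounds**
F1 | step 2 | sodium cross-conjugated enolate of (S)-carvone | C=C(C)[C@H]1CC=C(C)C([O-])=C1.[Na+]
F2 | step 2 | sodium alkoxide of (5R,6R)-6-hydroxycarvone | C=C(C)[C@H]1CC=C(C)C(=O)[C@@H]1[O-].[Na+]
F0 | step 9 | none | none
F3 | step 13 | (1R,6R)-3-methyl-2-oxo-6-(prop-1-en-2-yl)cyclohex-3-en-1-yl (E)-2-methyl-4-{[(E)-2-methylbut-2-enoyl]oxy}but-2-enoate | C=C(C)[C@H]1CC=C(C)C(=O)[C@@H]1OC(=O)/C(C)=C/COC(=O)/C(C)=C/C
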